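The angular methyl C20 (labdane numbering throughout) is disconnected from quaternary C10. C10 lies β to C8, the ring B carbon that must carry oxygen anyway as forerunner of the C8=C17 methylene. In the key step an 8β-hydroxyl steers a zinc carbenoid onto the β face of the tetrasubstituted C9=C10 alkene of ring B. One operation forms C10–C20, a sacrificial C9–C20 bond and a cyclopropane, and fixes C10. Electron transfer to the derived C8 ketone later cuts C9–C20, releases the strain and leaves the methyl. The precursor is a 17,20-dinorlabd-9(10)-en-8β-ol with 5α-H, an axial C19 benzyl ester and an O15 benzyl ether.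

Key step: step 11

Assumption: the sense of induction of the copper–carbene catalyst on the benzyl enone ester is not taken as known. The ligand is used as the enantiomer for which a trial run shows methyl delivery to the required alkene face.
Convention: α is below and β above the decalin plane in the usual labdane drawing.

Step 1
Reactants: 1 methyl 3-oxocyclohex-1-ene-1-carboxylate
Product: 2 benzyl 3-oxocyclohex-1-ene-1-carboxylate
Conditions: BnOH (1.5 equiv), Ti(OiPr)4 (5 mol %), toluene, reflux, MeOH removed over 4 Å sieves
Reagents that add atoms: benzyl alcohol, OCc1ccccc1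
Why: Titanate-catalysed transesterification is an equilibrium pulled over by removal of methanol, and it is done while the ester is still an unhindered sp2-bound group, because the later axial neopentyl C19 ester resists hydrolysis whereas a benzyl ester falls to the dissolving metal already needed in step 13.

Step 2
Reactants: 2 benzyl 3-oxocyclohex-1-ene-1-carboxylate; 3 dimethylzinc
Product: 5 benzyl (1S)-1-methyl-3-(triethylsilyloxy)cyclohex-2-ene-1-carboxylate, via methylzinc enolate 4 (not isolated)
Conditions: Me2Zn (3 equiv), (CuOTf)2·C6H6 (2.5 mol %), chiral aryloxide-tethered NHC (5 mol %, enantiomer chosen for the configuration of 5, from trans-1-(2'-hydroxybiphenyl-2-yl)-3-mesityl-4,5-diphenylimidazolinium chloride and Ag2O), Et2O, −30 to −15 °C; then TESOTf (3.5 equiv), −30 to 0 °C; cold aq NaHCO3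
Reagents that add atoms: dimethylzinc, C[Zn]C; triethylsilyl trifluoromethanesulfonate, CC[Si](CC)(CC)OS(=O)(=O)C(F)(F)F
Why: Copper-catalysed asymmetric conjugate addition of a dialkylzinc to a cyclic γ-keto enoate, a known way to all-carbon quaternary centres, places methyl on the ester-bearing carbon β to the ketone (the stronger acceptor), the chiral carbene on copper choosing the alkene face and so setting C4 as S, and O-silylation of the zinc enolate stores the C5=C10 enolate regiochemistry, which deprotonation of the ketone would not give.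

Step 3
Reactants: 6 (S)-citronellol
Product: 7 (S)-citronellyl benzyl ether
Conditions: NaH, BnBr, Bu4NI (cat), THF, 0 °C to rt
Reagents that add atoms: benzyl bromide, BrCc1ccccc1
Why: Williamson ether synthesis on a primary alkoxide, benzyl being chosen for O15 because it tolerates every step up to 12 and leaves in step 13 without an operation of its own, while C13 is not touched.

Step 4
Reactants: 7 (S)-citronellyl benzyl ether
Product: 9 (4S)-6-(benzyloxy)-4-methylhexan-1-ol, via ozonide 8 (not isolated)
Conditions: O3, CH2Cl2, −78 °C (stopped at the end point); then NaBH4, MeOH, −78 °C to rt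
Reagents that add atoms: ozone, [O-][O+]=O
Why: Ozonolysis of the only alkene followed by borohydride reduction of the ozonide gives the primary alcohol whose carbinol carbon becomes C9, the electron-rich trisubstituted alkene reacting far faster than the benzyl ether.

Step 5
Reactants: 9 (4S)-6-(benzyloxy)-4-methylhexan-1-ol
Product: 10 benzyl (3S)-6-bromo-3-methylhexyl ether
Conditions: CBr4, PPh3, CH2Cl2, 0 °C
Reagents that add atoms: carbon tetrabromide, BrC(Br)(Br)Br
Why: Appel reaction, an SN2 displacement of the oxyphosphonium ion at a primary carbon under neutral conditions that leave the benzyl ether and C13 alone.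

Step 6
Reactants: 10 benzyl (3S)-6-bromo-3-methylhexyl ether; 11 acrolein
Product: 13 (7S)-9-(benzyloxy)-7-methylnon-1-en-3-ol (both C3 epimers), via Grignard reagent 12 (not isolated)
Conditions: Mg, THF, 40 °C; then acrolein, THF, −78 to −20 °C; aq NH4Cl
Reagents that add atoms: acrolein, C=CC=O
Why: Grignard reagents add 1,2 to acrolein, which supplies C6–C8 and puts the oxygen on C8 one carbon beyond C9 (vinyl addition to the ozonolysis aldehyde would give a chain one carbon short), and the new carbinol centre forms as a mixture that step 7 erases.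

Step 7
Reactants: 13 (7S)-9-(benzyloxy)-7-methylnon-1-en-3-ol
Product: 14 (7S)-9-(benzyloxy)-7-methylnon-1-en-3-one
Conditions: Dess–Martin periodinane, NaHCO3, CH2Cl2, 0 °C to rt; used at once
Reagents that add atoms: none
Why: Dess–Martin oxidation of a secondary allylic alcohol is fast and neutral when buffered, so the polymerisable vinyl ketone is obtained without base or heat.

Step 8
Reactants: 5 benzyl (1S)-1-methyl-3-(triethylsilyloxy)cyclohex-2-ene-1-carboxylate; 14 (7S)-9-(benzyloxy)-7-methylnon-1-en-3-one
Product: 16 benzyl (1S,2S)-2-[(7S)-9-(benzyloxy)-7-methyl-3-oxononyl]-1-methyl-3-oxocyclohexane-1-carboxylate, via trichlorotitanium enolate 15 (not isolated)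
Conditions: TiCl4 (1.1 equiv), CH2Cl2, −78 °C; H2O quench
Reagents that add atoms: none
Why: Mukaiyama–Michael addition, in which C5 of the regiodefined enol ether attacks the unhindered CH2 terminus of the TiCl4-activated vinyl ketone without the base that polymerises vinyl ketones and scrambles enolates, and C5 is set by axial attack anti to the C4–CH3 bond (the better σ donor, pseudoaxial in the reacting half-chair, the flat ester lying near the enol plane), which puts C6 cis to the ester (5α-H), although only a moderate bias is counted on because methyl and ester differ little in size.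

Step 9
Reactants: 16 benzyl (1S,2S)-2-[(7S)-9-(benzyloxy)-7-methyl-3-oxononyl]-1-methyl-3-oxocyclohexane-1-carboxylate
Product: 18 benzyl 15-(benzyloxy)-8-oxo-17,20-dinorlabd-9(10)-en-19-oate (5α-H; 13S), via ketol 17 (not isolated)
Conditions: KOt-Bu (0.3 equiv), t-BuOH–THF, 0 °C to rt; chromatography
Reagents that add atoms: none
Why: Intramolecular aldol condensation (the ring-closing half of a Robinson annulation), in which only attack of C9 on the C10 ketone gives a six-membered ketol able to dehydrate, so reversible alternatives drain into the tetrasubstituted enone, while the non-nucleophilic base spares the benzyl ester, its small amount and the low temperature limit C5 epimerisation through the extended dienolate, and any 5β-H epimer is removed by chromatography here.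

Step 10
Reactants: 18 benzyl 15-(benzyloxy)-8-oxo-17,20-dinorlabd-9(10)-en-19-oate
Product: 19 benzyl 15-(benzyloxy)-8β-hydroxy-17,20-dinorlabd-9(10)-en-19-oate (8S)
Conditions: (R)-Me-CBS [(3aR)-1-methyl-3,3-diphenyltetrahydro-1H,3H-pyrrolo[1,2-c][1,3,2]oxazaborole, 0.3 equiv], BH3·SMe2, THF, −30 °C; MeOH
Reagents that add atoms: none
Why: Corey–Bakshi–Shibata reduction is used because the 8β-alcohol is the pseudoaxial one, which small hydrides attacking axially would not give, so the face is chosen by the catalyst, which treats the fully substituted alkenyl carbon C9 as the large group and C7H2 as the small one and in its (R) form delivers hydride to the α face, setting C8 as S, while borane leaves the hindered ester and the tetrasubstituted alkene alone at this temperature.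

Step 11
Reactants: 19 benzyl 15-(benzyloxy)-8β-hydroxy-17,20-dinorlabd-9(10)-en-19-oate; 20 diiodomethane
Product: 22 benzyl 15-(benzyloxy)-8β-hydroxy-9β,20-cyclo-17-norlabdan-19-oate, via ethylzinc alkoxide 21 (not isolated)
Conditions: Et2Zn (6 equiv), CH2I2 (12 equiv), CH2Cl2, −15 °C to rt; aq NH4Cl
Reagents that add atoms: diiodomethane, ICI
Why: Et2Zn deprotonates the 8β-hydroxyl, the zinc alkoxide 21 binds an iodomethylzinc carbenoid made from further Et2Zn and CH2I2, and the bound carbenoid hands its CH2 to C9=C10 through the concerted butterfly transition state, C10–C20 and C9–C20 forming together as zinc iodide leaves. The closest known reaction type is the Furukawa variant of the hydroxyl-directed Simmons–Smith cyclopropanation of cyclohexenols and octalinols, the established first half of an angular methylation. The one ring closed, cyclopropane C9–C10–C20, arises by suprafacial [2+1] addition of the carbenoid carbon across the alkene, so it can only be cis-fused to ring B. C10 (C20 β, trans to 5α-H) and C9 (C20 β, C11 tilted to the α side for the time being) are both controlled by the C8 carbinol centre, since the metal that carries the CH2 is tied to the β oxygen. The step needs β-face selectivity although the axial C19 ester crowds that face, and it needs enough rate on a tetrasubstituted alkene: the pseudoaxial allylic alkoxide sits directly over the β lobes of the π bond and makes the delivery intramolecular, the alkene is electron-rich, and the ester carbonyl on the same face can serve as a second ligand for zinc rather than as a mere obstacle. Chemoselectivity is not an issue because this is the only alkene and the benzyl ether and benzyl ester are inert to the carbenoid.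

Step 12
Reactants: 22 benzyl 15-(benzyloxy)-8β-hydroxy-9β,20-cyclo-17-norlabdan-19-oate
Product: 23 benzyl 15-(benzyloxy)-8-oxo-9β,20-cyclo-17-norlabdan-19-oate
Conditions: Dess–Martin periodinane, NaHCO3, CH2Cl2, 0 °C to rt
Reagents that add atoms: none
Why: Dess–Martin oxidation under bicarbonate buffer converts the hindered secondary cyclopropyl carbinol into the ketone without the acid that could trigger cyclopropylcarbinyl cation rearrangement, and C8 ceases to be a stereocentre once its directing work is done.

Step 13
Reactants: 23 benzyl 15-(benzyloxy)-8-oxo-9β,20-cyclo-17-norlabdan-19-oate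
Product: 25 15-hydroxy-8-oxo-17-norlabdan-19-oic acid (9α-H; 10β-CH3), via trilithium enolate 24 (not isolated)
Conditions: Li (15 equiv), NH3(l)–THF, −78 to −33 °C, no proton donor; isoprene, then solid NH4Cl; aq HCl to pH 3
Reagents that add atoms: none
Why: Dissolving-metal reduction, in which the ketyl of the rigid bicyclo[4.1.0]heptan-2-one cleaves the external C9–C20 bond that overlaps with the carbonyl π system (C9–C10 lies near its nodal plane), turning C20 into the 10β-methyl and storing the ketone as its reduction-proof C8–C9 lithium enolate, while the same electrons cleave both benzylic C–O bonds, and C9 is set on quenching by axial protonation from the α face, anti to the new methyl, which is also the thermodynamic result with the chain equatorial.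

Step 14
Reactants: 25 15-hydroxy-8-oxo-17-norlabdan-19-oic acid; 26 methyltriphenylphosphonium bromide
Product: 27 imbricatolic acid [(13S)-15-hydroxylabd-8(17)-en-19-oic acid]
Conditions: Ph3PCH3Br (8 equiv), KOt-Bu (7.5 equiv), toluene–THF, rt to 70 °C; aq HCl to pH 3
Reagents that add atoms: methyltriphenylphosphonium bromide, C[P+](c1ccccc1)(c1ccccc1)c1ccccc1.[Br-]
Why: Wittig methylenation with a large excess of ylide, the first equivalents of base being consumed by the acid and the alcohol, is the standard way to turn hindered 17-norlabdan-8-ones into 8(17)-alkenes, and the basic medium levels C9 to its equatorial, thermodynamic configuration before olefination.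

Step 15
Reactants: 27 imbricatolic acid; 28 2,2,2-trifluoroethyl formate
Product: 29 (13S)-15-(formyloxy)labd-8(17)-en-19-oic acid (CNP0494097.1)
Conditions: HCO2CH2CF3 (excess), THF, 60 °C
Reagents that add atoms: 2,2,2-trifluoroethyl formate, O=COCC(F)(F)F
Why: Formyl transfer (transesterification) from an activated formate acylates the unhindered primary alcohol under neutral conditions, which neither activate the hindered C19 acid nor isomerise the acid-sensitive exocyclic alkene.

Compound list
1 | methyl 3-oxocyclohex-1-ene-1-carboxylate | COC(=O)C1=CC(=O)CCC1 | starting material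
2 | benzyl 3-oxocyclohex-1-ene-1-carboxylate | O=C(OCc1ccccc1)C1=CC(=O)CCC1 | intermediate
3 | dimethylzinc | C[Zn]C | starting material
4 | methylzinc enolate of benzyl (1S)-1-methyl-3-oxocyclohexane-1-carboxylate | C[Zn]OC1=C[C@@](C)(C(=O)OCc2ccccc2)CCC1 | intermediate
5 | benzyl (1S)-1-methyl-3-(triethylsilyloxy)cyclohex-2-ene-1-carboxylate | CC[Si](CC)(CC)OC1=C[C@@](C)(C(=O)OCc2ccccc2)CCC1 | intermediate
6 | (S)-citronellol | CC(C)=CCC[C@H](C)CCO | starting material
7 | (S)-citronellyl benzyl ether | CC(C)=CCC[C@H](C)CCOCc1ccccc1 | intermediate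
8 | 5-[(3S)-5-(benzyloxy)-3-methylpentyl]-3,3-dimethyl-1,2,4-trioxolane | CC1(C)OOC(CC[C@H](C)CCOCc2ccccc2)O1 | intermediate
9 | (4S)-6-(benzyloxy)-4-methylhexan-1-ol | OCCC[C@H](C)CCOCc1ccccc1 | intermediate
10 | benzyl (3S)-6-bromo-3-methylhexyl ether | BrCCC[C@H](C)CCOCc1ccccc1 | intermediate
11 | acrolein | C=CC=O | starting material
12 | [(4S)-6-(benzyloxy)-4-methylhexyl]magnesium bromide | Br[Mg]CCC[C@H](C)CCOCc1ccccc1 | intermediate
13 | (7S)-9-(benzyloxy)-7-methylnon-1-en-3-ol, C3 epimers | C=CC(O)CCC[C@H](C)CCOCc1ccccc1 | intermediate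
14 | (7S)-9-(benzyloxy)-7-methylnon-1-en-3-one | C=CC(=O)CCC[C@H](C)CCOCc1ccccc1 | intermediate
15 | trichlorotitanium C7=C8 enolate of 16 | Cl[Ti](Cl)(Cl)OC(CCC[C@H](C)CCOCc1ccccc1)=CC[C@@H]1C(=O)CCC[C@]1(C)C(=O)OCc1ccccc1 | intermediate
16 | benzyl (1S,2S)-2-[(7S)-9-(benzyloxy)-7-methyl-3-oxononyl]-1-methyl-3-oxocyclohexane-1-carboxylate | O=C1CCC[C@](C)(C(=O)OCc2ccccc2)[C@@H]1CCC(=O)CCC[C@H](C)CCOCc1ccccc1 | intermediate
17 | benzyl 15-(benzyloxy)-10-hydroxy-8-oxo-17,20-dinorlabdan-19-oate, C9 and C10 undefined | O=C1CC[C@@H]2C(O)(CCC[C@]2(C)C(=O)OCc3ccccc3)C1CC[C@H](C)CCOCc1ccccc1 | intermediate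
18 | benzyl 15-(benzyloxy)-8-oxo-17,20-dinorlabd-9(10)-en-19-oate | O=C1CC[C@@H]2C(CCC[C@]2(C)C(=O)OCc3ccccc3)=C1CC[C@H](C)CCOCc1ccccc1 | intermediate
19 | benzyl 15-(benzyloxy)-8β-hydroxy-17,20-dinorlabd-9(10)-en-19-oate | O[C@H]1CC[C@@H]2C(CCC[C@]2(C)C(=O)OCc3ccccc3)=C1CC[C@H](C)CCOCc1ccccc1 | intermediate
20 | diiodomethane | ICI | starting material
21 | ethylzinc 8β-alkoxide of 19 | CC[Zn]O[C@H]1CC[C@@H]2C(CCC[C@]2(C)C(=O)OCc3ccccc3)=C1CC[C@H](C)CCOCc1ccccc1 | intermediate
22 | benzyl 15-(benzyloxy)-8β-hydroxy-9β,20-cyclo-17-norlabdan-19-oate | O[C@H]1CC[C@@H]2[C@@]3(CCC[C@]2(C)C(=O)OCc4ccccc4)C[C@@]13CC[C@H](C)CCOCc1ccccc1 | intermediate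
23 | benzyl 15-(benzyloxy)-8-oxo-9β,20-cyclo-17-norlabdan-19-oate | O=C1CC[C@@H]2[C@@]3(CCC[C@]2(C)C(=O)OCc4ccccc4)C[C@@]13CC[C@H](C)CCOCc1ccccc1 | intermediate
24 | trilithium salt of 25 (C8–C9 enolate, C19 carboxylate, O15 alkoxide) | [Li]OC1=C(CC[C@H](C)CCO[Li])[C@@]2(C)CCC[C@](C)(C(=O)O[Li])[C@@H]2CC1 | intermediate
25 | 15-hydroxy-8-oxo-17-norlabdan-19-oic acid | O=C1CC[C@@H]2[C@](C)(CCC[C@]2(C)C(=O)O)[C@H]1CC[C@H](C)CCO | intermediate
26 | methyltriphenylphosphonium bromide | C[P+](c1ccccc1)(c1ccccc1)c1ccccc1.[Br-] | starting material
27 | imbricatolic acid, (13S)-15-hydroxylabd-8(17)-en-19-oic acid | C=C1CC[C@@H]2[C@](C)(CCC[C@]2(C)C(=O)O)[C@H]1CC[C@H](C)CCO | intermediate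
28 | 2,2,2-trifluoroethyl formate | O=COCC(F)(F)F | starting material
29 | (1S,4aR,5S,8aR)-5-[(3S)-5-(formyloxy)-3-methylpentyl]-1,4a-dimethyl-6-methylidenedecahydronaphthalene-1-carboxylic acid | C=C1CC[C@@H]2[C@](C)(CCC[C@]2(C)C(=O)O)[C@H]1CC[C@H](C)CCOC=O | target

Total step count: 15. Longest linear sequence: 13 steps (steps 3 to 15, from (S)-citronellol 6).

Steps most likely to fail

Step 11. Methylene transfer may stall, because the alkene is tetrasubstituted and the axial C19 ester crowds the face that must be attacked. The carbenoid could then decay before it reacts.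
- The fallback keeps the 8β-oxygen as anchor but tethers a radical to it instead of a carbenoid. It sets out from 19.
- Silylation with BrCH2SiMe2Cl and Et3N gives the (bromomethyl)dimethylsilyl ether F1.
- Bu3SnH and AIBN in refluxing benzene generate the α-silyl radical, which should close in the 6-endo mode onto C10. This mode is favoured when the proximal alkene carbon, here C9, is fully substituted. The C9 radical then takes hydrogen from the open α face to give the cyclic siloxane F2.
- Bu4NF in hot DMF cleaves the Si–O and Si–C bonds (protodesilylation) and leaves the 10β-methyl 8β-alcohol F3.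
- Dess–Martin oxidation gives the dibenzyl keto ester F4.
- Hydrogenolysis (H2, Pd/C, EtOAc) removes both benzyl groups and rejoins the route at 25.

Step 8. Bond formation beside quaternary C4 may be sluggish, so that the vinyl ketone polymerises. Facial selectivity at C5 may also be poor, because methyl and ester offer little steric contrast.
- The fallback replaces substrate control by ligand control and uses a small electrophile. It sets out from 5.
- Asymmetric Tsuji–Trost allylation of the silyl enol ether should give the 2-allyl ketone F5. The reagents are diallyl carbonate, Bu4N[Ph3SiF2], Pd2(dba)3 and the antipode of 4-tert-butyl-2-[2-(diphenylphosphino)phenyl]-4,5-dihydrooxazole matched to 5α-H, in THF.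
- 9-BBN followed by NaBO3 gives the primary alcohol F6, and Dess–Martin oxidation gives the keto aldehyde F7.
- Grignard reagent 12 at −78 °C adds to the aldehyde in preference to the hindered ketone and gives the hydroxy ketone F8.
- A second Dess–Martin oxidation returns to the route at 16.

Step 10. Facial selectivity may erode if catalyst control is opposed by the preference of the enone for axial hydride attack.
- The fallback accepts that preference and inverts afterwards. It sets out from 18.
- Luche reduction (NaBH4, CeCl3·7H2O, MeOH) should give the pseudoequatorial 8α-alcohol F9.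
- Mitsunobu reaction with 4-nitrobenzoic acid, PPh3 and diisopropyl azodicarboxylate inverts C8 to the 8β-(4-nitrobenzoate) F10.
- Methanolysis with K2CO3 in MeOH leaves the hindered benzyl ester intact and returns to the route at 19.

Further compounds
F1 | step 11 | benzyl 15-(benzyloxy)-8β-[(bromomethyl)dimethylsilyloxy]-17,20-dinorlabd-9(10)-en-19-oate | BrC[Si](C)(C)O[C@H]1CC[C@@H]2C(CCC[C@]2(C)C(=O)OCc3ccccc3)=C1CC[C@H](C)CCOCc1ccccc1
F2 | step 11 | benzyl 15-(benzyloxy)-8β,20-(dimethylsilanediyloxy)-17-norlabdan-19-oate (ring O8–SiMe2–C20) | C[Si]3(C)O[C@H]1CC[C@@H]2[C@](C3)(CCC[C@]2(C)C(=O)OCc4ccccc4)[C@H]1CC[C@H](C)CCOCc1ccccc1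
F3 | step 11 | benzyl 15-(benzyloxy)-8β-hydroxy-17-norlabdan-19-oate | O[C@H]1CC[C@@H]2[C@](C)(CCC[C@]2(C)C(=O)OCc3ccccc3)[C@H]1CC[C@H](C)CCOCc1ccccc1
F4 | step 11 | benzyl 15-(benzyloxy)-8-oxo-17-norlabdan-19-oate | O=C1CC[C@@H]2[C@](C)(CCC[C@]2(C)C(=O)OCc3ccccc3)[C@H]1CC[C@H](C)CCOCc1ccccc1
F5 | step 8 | benzyl (1S,2S)-1-methyl-3-oxo-2-(prop-2-en-1-yl)cyclohexane-1-carboxylate | O=C1CCC[C@](C)(C(=O)OCc2ccccc2)[C@@H]1CC=C
F6 | step 8 | benzyl (1S,2S)-2-(3-hydroxypropyl)-1-methyl-3-oxocyclohexane-1-carboxylate | O=C1CCC[C@](C)(C(=O)OCc2ccccc2)[C@@H]1CCCO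
F7 | step 8 | benzyl (1S,2S)-1-methyl-3-oxo-2-(3-oxopropyl)cyclohexane-1-carboxylate | O=C1CCC[C@](C)(C(=O)OCc2ccccc2)[C@@H]1CCC=O
F8 | step 8 | benzyl (1S,2S)-2-[(7S)-9-(benzyloxy)-3-hydroxy-7-methylnonyl]-1-methyl-3-oxocyclohexane-1-carboxylate | O=C1CCC[C@](C)(C(=O)OCc2ccccc2)[C@@H]1CCC(O)CCC[C@H](C)CCOCc1ccccc1
F9 | step 10 | benzyl 15-(benzyloxy)-8α-hydroxy-17,20-dinorlabd-9(10)-en-19-oate | O[C@@H]1CC[C@@H]2C(CCC[C@]2(C)C(=O)OCc3ccccc3)=C1CC[C@H](C)CCOCc1ccccc1
F10 | step 10 | benzyl 15-(benzyloxy)-8β-(4-nitrobenzoyloxy)-17,20-dinorlabd-9(10)-en-19-oate | O=C(O[C@H]1CC[C@@H]2C(CCC[C@]2(C)C(=O)OCc3ccccc3)=C1CC[C@H](C)CCOCc1ccccc1)c1ccc(cc1)[N+](=O)[O-]
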